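Assumption: the target has no stereocentre or other stereogenic element, so "single enantiomer" means the achiral compound as drawn; hydrazine is used as its commercial monohydrate.

**Retrosynthetic overview**
1. Target ⇐ its tribenzyl precursor (one benzyl ester, two benzyl ethers) by a single global hydrogenolysis.
2. Key C–C bond: ring-A C6–CH2 of the heptyl chain, made last on the assembled depside. An aryl triflate carbon is joined to C1 of heptanal, which acts as an alkyl-carbanion equivalent through its N–H hydrazone (Ni catalysis, loss of N2).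
3. Aryl triflate ⇐ monotriflation of a symmetric 2,6-dihydroxybenzoate whose 4-OH is already blocked by the depside ester itself.
4. Depside ester ⇐ benzyl 2,4,6-trihydroxybenzoate (4-OH) + 2,4-di-O-benzylorsellinic acid.
5. No ring is formed: both benzene rings are bought (2,4,6-trihydroxybenzoic acid and methyl orsellinate).

**Route**

Step 1
Reactants: 1 2,4,6-trihydroxybenzoic acid
Product: 2 benzyl 2,4,6-trihydroxybenzoate
Conditions: BnBr (1.05 equiv), KHCO3 (1.1 equiv), DMF, rt, 16 h
Reagents that add atoms: benzyl bromide, BrCc1ccccc1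
Why: SN2 O-alkylation of the carboxylate (benzyl esterification) with bicarbonate as base, which is too weak to ionise the phenols, so only the ester forms and the acid is never heated enough to decarboxylate.

Step 2
Reactants: 3 methyl orsellinate (methyl 2,4-dihydroxy-6-methylbenzoate)
Product: 5 2,4-bis(benzyloxy)-6-methylbenzoic acid, via methyl 2,4-bis(benzyloxy)-6-methylbenzoate 4 (not isolated)
Conditions: BnBr (2.3 equiv), K2CO3 (3 equiv), DMSO, 50 °C; then 6 M aq KOH, 90 °C; HCl work-up
Reagents that add atoms: benzyl bromide, BrCc1ccccc1; potassium hydroxide, [K+].[OH-]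
Why: Williamson etherification of both phenols (the chelated 2-OH needs warm DMSO) followed in the same pot by saponification of the hindered methyl ester with KOH in aqueous DMSO, conditions to which benzyl aryl ethers are inert.

Step 3
Reactants: 5 2,4-bis(benzyloxy)-6-methylbenzoic acid; 2 benzyl 2,4,6-trihydroxybenzoate; 6 trifluoroacetic anhydride
Product: 8 benzyl 4-{[2,4-bis(benzyloxy)-6-methylbenzoyl]oxy}-2,6-dihydroxybenzoate, via mixed trifluoroacetic anhydride 7 (not isolated)
Conditions: TFAA (3 equiv), toluene, rt, 4 h; aq NaHCO3 work-up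
Reagents that add atoms: none
Why: Mixed-anhydride depside esterification, in which TFAA turns the 2,6-disubstituted acid into an acylium-like mixed anhydride that acylates the only unhindered, non-chelated phenol (4-OH) of 2 while the two ester-chelated ortho-OH groups stay free.

Step 4
Reactants: 8 benzyl 4-{[2,4-bis(benzyloxy)-6-methylbenzoyl]oxy}-2,6-dihydroxybenzoate
Product: 9 benzyl 4-{[2,4-bis(benzyloxy)-6-methylbenzoyl]oxy}-2-hydroxy-6-{[(trifluoromethyl)sulfonyl]oxy}benzoate
Conditions: Tf2O (1.05 equiv), pyridine (2.5 equiv), CH2Cl2, −40 to 0 °C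
Reagents that add atoms: trifluoromethanesulfonic anhydride, O=S(=O)(OS(=O)(=O)C(F)(F)F)C(F)(F)F
Why: Desymmetrising O-triflation of one of two equivalent phenols, which stops at the monotriflate because the remaining OH is then locked in a strong hydrogen bond to the ester carbonyl on a more electron-poor ring.

Step 5
Reactants: 9 benzyl 4-{[2,4-bis(benzyloxy)-6-methylbenzoyl]oxy}-2-hydroxy-6-{[(trifluoromethyl)sulfonyl]oxy}benzoate; 10 heptanal; 11 hydrazine monohydrate
Product: 14 benzyl 4-{[2,4-bis(benzyloxy)-6-methylbenzoyl]oxy}-6-heptyl-2-hydroxybenzoate, via heptanal hydrazone 12 (not isolated), via benzylic diazene 13 (not isolated)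
Conditions: 10 (3 equiv), 11 (3 equiv), THF, 4 Å MS, rt, 1 h; then 9, Ni(cod)2 (10 mol%), PMe3 (40 mol%), K3PO4 (3 equiv), THF, 60 °C, 16 h
Reagents that add atoms: none
Why: Proposed new method: this extends the known Ni(0)/PMe3-catalysed denitrogenative cross-coupling of aryl-aldehyde N–H hydrazones with aryl halides and sulfonates (Wolff–Kishner-type carbonyl umpolung, the closest known reaction type) to an enolisable aliphatic hydrazone and an ester-bearing triflate. The electron-poor C–OTf bond ortho to the ester adds quickly to Ni(0); the deprotonated hydrazone binds nickel through nitrogen and forms the C–C bond at its carbon terminus to give diazene 13, which loses N2 under base and is protonated at the benzylic carbon. Both esters are di-ortho-substituted (mesitoate-like) and the base is anhydrous, non-nucleophilic K3PO4, so acyl cleavage should be slower than coupling. The transient stereocentre of racemic 13 is erased on loss of N2.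

Step 6
Reactants: 14 benzyl 4-{[2,4-bis(benzyloxy)-6-methylbenzoyl]oxy}-6-heptyl-2-hydroxybenzoate
Product: 15 4-[(2,4-dihydroxy-6-methylbenzoyl)oxy]-6-heptyl-2-hydroxybenzoic acid
Conditions: H2 (1 atm), 10% Pd/C, EtOAc, rt
Reagents that add atoms: none
Why: Global catalytic hydrogenolysis (O-debenzylation) of the benzyl ester and both benzyl ethers under neutral conditions leaves the aryl depside ester and the salicylic acid untouched; there is no stereocentre to set.

**Compound list**
1 | 2,4,6-trihydroxybenzoic acid | OC(=O)c1c(O)cc(O)cc1O | starting material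
2 | benzyl 2,4,6-trihydroxybenzoate | O=C(OCc1ccccc1)c1c(O)cc(O)cc1O | intermediate
3 | methyl orsellinate (methyl 2,4-dihydroxy-6-methylbenzoate) | COC(=O)c1c(C)cc(O)cc1O | starting material
4 | methyl 2,4-bis(benzyloxy)-6-methylbenzoate | COC(=O)c1c(C)cc(OCc2ccccc2)cc1OCc1ccccc1 | intermediate (not isolated)
5 | 2,4-bis(benzyloxy)-6-methylbenzoic acid | OC(=O)c1c(C)cc(OCc2ccccc2)cc1OCc1ccccc1 | intermediate
6 | trifluoroacetic anhydride | O=C(OC(=O)C(F)(F)F)C(F)(F)F | starting material
7 | 2,4-bis(benzyloxy)-6-methylbenzoic trifluoroacetic anhydride | O=C(OC(=O)C(F)(F)F)c1c(C)cc(OCc2ccccc2)cc1OCc1ccccc1 | intermediate (not isolated)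
8 | benzyl 4-{[2,4-bis(benzyloxy)-6-methylbenzoyl]oxy}-2,6-dihydroxybenzoate | O=C(OCc1ccccc1)c1c(O)cc(OC(=O)c2c(C)cc(OCc3ccccc3)cc2OCc2ccccc2)cc1O | intermediate
9 | benzyl 4-{[2,4-bis(benzyloxy)-6-methylbenzoyl]oxy}-2-hydroxy-6-{[(trifluoromethyl)sulfonyl]oxy}benzoate | O=C(OCc1ccccc1)c1c(O)cc(OC(=O)c2c(C)cc(OCc3ccccc3)cc2OCc2ccccc2)cc1OS(=O)(=O)C(F)(F)F | intermediate
10 | heptanal | CCCCCCC=O | starting material
11 | hydrazine monohydrate | NN.O | starting material
12 | (E)-heptanal hydrazone (heptylidenehydrazine) | CCCCCC/C=N/N | intermediate (not isolated)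
13 | benzyl 4-{[2,4-bis(benzyloxy)-6-methylbenzoyl]oxy}-2-(1-diazenylheptyl)-6-hydroxybenzoate (racemic, transient) | CCCCCCC(N=N)c1cc(OC(=O)c2c(C)cc(OCc3ccccc3)cc2OCc2ccccc2)cc(O)c1C(=O)OCc1ccccc1 | intermediate (not isolated)
14 | benzyl 4-{[2,4-bis(benzyloxy)-6-methylbenzoyl]oxy}-6-heptyl-2-hydroxybenzoate | CCCCCCCc1cc(OC(=O)c2c(C)cc(OCc3ccccc3)cc2OCc2ccccc2)cc(O)c1C(=O)OCc1ccccc1 | intermediate
15 | 4-[(2,4-dihydroxy-6-methylbenzoyl)oxy]-6-heptyl-2-hydroxybenzoic acid | CCCCCCCc1cc(OC(=O)c2c(C)cc(O)cc2O)cc(O)c1C(=O)O | target

**Totals**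
Total step count: 6. Longest linear sequence: 5 steps (3 → 5 → 8 → 9 → 14 → 15; the branch from 1 is equally long).

**Steps most likely to fail, with fallbacks**

Step 5 is the riskiest. The aliphatic hydrazone may be lost to azine formation or simple Wolff–Kishner reduction. Residual hydrazine or hydroxide may also cleave the triflate or the depside ester before coupling. The fallback sets out again from triflate 9 and comes back to the route at 14. It is a nickel-catalysed reductive cross-electrophile coupling with purchased 1-bromoheptane (NiBr2·glyme 10 mol%, 4,4′-di-tert-butyl-2,2′-bipyridine, Zn dust, NaI, DMA, 60 °C). The polarity reversal then happens at nickel, and no base or nitrogen nucleophile touches the esters. This detour makes no new compound (F0).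

Step 3 is next. The phloroglucinol-type ring of 2 may be C-acylated by the acylium-like mixed anhydride, a second OH may be acylated, or 2 may be too insoluble in toluene. The fallback sets out from acid 5 and comes back at 8. Oxalyl chloride with catalytic DMF in CH2Cl2 gives 2,4-bis(benzyloxy)-6-methylbenzoyl chloride F1. This is added at 0 °C to 2 and K2CO3 (1.1 equiv) in acetone. Selectivity then rests on acidity: only the 4-OH para to the ester is ionised, and that phenoxide is O-acylated.

Step 4 is third. Bis-triflation is possible, and the electron-poor triflate next to a free phenol may hydrolyse on work-up or on silica. The fallback sets out from 8 and comes back at 14, by-passing 9. TsCl (1.05 equiv) and K2CO3 in acetone at rt give the more robust monotosylate benzyl 4-{[2,4-bis(benzyloxy)-6-methylbenzoyl]oxy}-2-hydroxy-6-{[(4-methylphenyl)sulfonyl]oxy}benzoate F2. Aryl tosylates are well-established electrophiles for the Ni/PMe3 hydrazone coupling, so F2 is used with 12 under the step 5 conditions and passes through 13 to 14.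

**Further compounds**
F0 | step 5 | none | none
F1 | step 3 | 2,4-bis(benzyloxy)-6-methylbenzoyl chloride | O=C(Cl)c1c(C)cc(OCc2ccccc2)cc1OCc1ccccc1
F2 | step 4 | benzyl 4-{[2,4-bis(benzyloxy)-6-methylbenzoyl]oxy}-2-hydroxy-6-{[(4-methylphenyl)sulfonyl]oxy}benzoate | Cc1ccc(cc1)S(=O)(=O)Oc1cc(OC(=O)c2c(C)cc(OCc3ccccc3)cc2OCc2ccccc2)cc(O)c1C(=O)OCc1ccccc1
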